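A direct plan would acylate the lithium enolate of an α-allyloxy aryl ketone with 2,4,6-trifluorobenzoyl chloride to the open-chain diketone A1, close ring C by intramolecular SNAr of the enolate oxygen on an ortho C–F bond to the difluoroflavone A2, exchange both remaining fluorides for allyloxide to reach the tetraallyl ether A3, remove the four allyl ethers to give 4'-O-benzylquercetin A4, sulfate O3, O7 and O3' to the trissulfate A5, and hydrogenolyse the benzyl ether.
Weakest, first: the exchange of the two ring A fluorides of A2 for allyloxide. Hot alkoxide would have to attack C5 next to the carbonyl yet spare C2 of the chromone, where conjugate addition would open ring C, so the oxygen pattern of ring A would be reached by a detour through C–F bonds at a late stage.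
Weakest, second: the allyl stretch. Four allyl ethers would be brought in by three different reagents and then all removed from A3 in a step that builds nothing.
Weakest, third: the run-up to A1. A Weinreb ketone synthesis after bromine–lithium exchange and a cryogenic enolate acylation (C- against O-acylation, retro-Claisen risk) would be spent on a diketone whose only stereocentre is erased at once.

**Retrosynthetic overview**
Ring A of the target carries O1, O5 and O7 in a 1,3,5-pattern around C4a: it is phloroglucinol, whose three ring CH carbons are equivalent. Ring C is therefore cut at C4–C4a and O1–C2, and free phloroglucinol is annulated in one thermal operation with an α-benzyloxy aroylacetate that brings ring B, C2, C3 and C4.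
Rings A and B are bought; ring C is the only ring formed, but from the other side: the C–C bond to the unfunctionalised C4a first, then O1–C2. There are no C–F bonds, no alkoxide on a chromone and no protecting group on ring A, and the 5-OH is born hydrogen-bonded to O4, which keeps it unsulfated.
O4' travels as a tosylate fixed on the ring B ester at the start; it is stable to heat and hydrogenolysis and is not expected to migrate to O3'. It is removed last by aqueous hydroxide, conditions under which aryl sulfate anions are inert.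
The only other protecting groups are two benzyl ethers, removed in one hydrogenolysis before any sulfate is present.
Key step: step 4

Assumption: the trissulfates 14 and 15 would be handled and isolated as potassium salts; names and SMILES show the neutral hydrogen sulfate forms. "Tosyl" means 4-methylbenzenesulfonyl.

Step 1
Reactants: 1 ethyl 3,4-dihydroxybenzoate; 2 p-toluenesulfonyl chloride
Product: 3 ethyl 3-hydroxy-4-(tosyloxy)benzoate
Conditions: TsCl (1.0 equiv), K2CO3 (1.1 equiv), acetone, 0 °C to rt
Reagents that add atoms: p-toluenesulfonyl chloride (2), Cc1ccc(S(=O)(=O)Cl)cc1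
Why: Regioselective O-sulfonylation, in which one equivalent of weak base should ionise only the 4-OH (para to the ester and the more acidic one), the same bias that directs monoalkylation of protocatechuates to O4.

Step 2
Reactants: 3 ethyl 3-hydroxy-4-(tosyloxy)benzoate; 4 benzyl bromide
Product: 5 ethyl 3-(benzyloxy)-4-(tosyloxy)benzoate
Conditions: BnBr (1.2 equiv), K2CO3, DMF, rt
Reagents that add atoms: benzyl bromide (4), BrCc1ccccc1
Why: Williamson ether synthesis on the remaining phenol, which should be fast compared with any sulfonyl transfer, since the neighbouring phenoxide cannot reach an in-line attack at sulfur through a five-membered ring.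

Step 3
Reactants: 5 ethyl 3-(benzyloxy)-4-(tosyloxy)benzoate; 6 ethyl 2-(benzyloxy)acetate
Product: 8 ethyl 2-(benzyloxy)-3-[3-(benzyloxy)-4-(tosyloxy)phenyl]-3-oxopropanoate, via lithium enolate 7 (not isolated)
Conditions: 6 (1.2 equiv), LiN(SiMe3)2 (2.4 equiv), THF, −78 °C; then 5, −78 to −10 °C; AcOH quench
Reagents that add atoms: ethyl 2-(benzyloxy)acetate (6), CCOC(=O)COCc1ccccc1
Why: Crossed Claisen condensation of a chelated α-alkoxy ester enolate with a non-enolisable aryl ester activated by its para sulfonyloxy group; the second equivalent of base stores 8 as its enolate, and the new centre C2 is racemic, labile and erased in step 4.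

Step 4
Reactants: 8 ethyl 2-(benzyloxy)-3-[3-(benzyloxy)-4-(tosyloxy)phenyl]-3-oxopropanoate; 9 phloroglucinol
Product: 12 3-(benzyloxy)-2-[3-(benzyloxy)-4-(tosyloxy)phenyl]-5,7-dihydroxy-4H-chromen-4-one, via aroylketene 10 (not isolated), via diketone 11 (not isolated)
Conditions: anhydrous 9 (1.5 equiv), neat melt or minimal Ph2O, 230–240 °C (microwave or preheated bath), Ar stream, 10–20 min
Reagents that add atoms: phloroglucinol (9), Oc1cc(O)cc(O)c1
Why: Mentzer pyrone synthesis (catalyst-free thermal Simonis-type condensation of a phenol with a β-keto ester), the reaction type that converts phloroglucinol and aroylacetates into 5,7-dihydroxyflavones: above about 200 °C the chelated enol of 8 should lose ethanol to give aroylketene 10, which C-acylates phloroglucinol (directly at carbon, or by reversible O-acylation and thermal Fries shift) and so forms the C4–C4a bond of diketone 11. Ring C then closes by 6-exo-trig addition of a flanking hydroxyl (the later O1) to the aryl ketone carbon C2, followed by loss of water to the aromatic pyranone. Regiochemistry cannot go wrong because the three CH carbons and the three hydroxyls of 9 are equivalent; the hydroxyl that does not close becomes the 5-OH hydrogen-bonded to O4, the third the 7-OH. The selectivity that matters is chromone against 4-arylcoumarin (Pechmann mode): no acid is present to activate the hindered α-substituted aryl ketone toward the ring, and aryl esters formed by O-acylation return to the ketene at this temperature, so material should drain into the irreversible C-acylation. A second annulation is disfavoured by the excess of 9 and by the deactivating acyl group, and the benzyl ethers and the aryl tosylate should tolerate a short neutral melt. No stereocentre is formed, and the labile centre C2 of 8 becomes sp2.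

Step 5
Reactants: 12 3-(benzyloxy)-2-[3-(benzyloxy)-4-(tosyloxy)phenyl]-5,7-dihydroxy-4H-chromen-4-one
Product: 13 2-[3-hydroxy-4-(tosyloxy)phenyl]-3,5,7-trihydroxy-4H-chromen-4-one (4'-O-tosylquercetin)
Conditions: H2 (1 atm), Pd/C, THF–MeOH, rt
Reagents that add atoms: none
Why: Catalytic hydrogenolysis of the two benzyl ethers (the enol ether at O3 and the aryl ether at O3'), under which an aryl sulfonate and the tetrasubstituted C2=C3 bond should not be reduced.

Step 6
Reactants: 13 4'-O-tosylquercetin
Product: 14 4'-O-tosylquercetin 3,7,3'-tris(hydrogen sulfate)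
Conditions: SO3·NMe3 (5 equiv), Et3N (10 equiv), DMF, 45 °C, Ar; aq. KHCO3; Sephadex LH-20 or C18
Reagents that add atoms: sulfur trioxide–trimethylamine complex, C[N+](C)(C)S(=O)(=O)[O-]
Why: O-sulfation of phenols by an amine–SO3 complex, in which the 3-, 7- and 3'-hydroxyls should react as ammonium phenoxides while the 5-OH, tied in a six-membered hydrogen bond to O4, characteristically stays free and O4' is blocked by the non-migrating tosylate.

Step 7
Reactants: 14 4'-O-tosylquercetin 3,7,3'-tris(hydrogen sulfate)
Product: 15 quercetin 3,3',7-trissulfate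
Conditions: KOH (1 M, degassed H2O), 45–50 °C, Ar; AcOH to pH 7; C18 or size-exclusion desalting
Reagents that add atoms: none
Why: Alkaline hydrolysis of an aryl sulfonate by hydroxide attack at sulfur, eased because the departing 4'-phenoxide is conjugated through C2=C3 with the C4 carbonyl; aryl sulfate monoester anions are inert to hydroxide, the 5-phenoxide formed in base shields C2 from conjugate attack, and without an alcohol cosolvent no alkylating alkyl tosylate can form.

**Compound list**
1 | ethyl 3,4-dihydroxybenzoate | CCOC(=O)c1ccc(O)c(O)c1 | starting material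
2 | p-toluenesulfonyl chloride | Cc1ccc(S(=O)(=O)Cl)cc1 | starting material
3 | ethyl 3-hydroxy-4-(tosyloxy)benzoate | CCOC(=O)c1ccc(OS(=O)(=O)c2ccc(C)cc2)c(O)c1 | intermediate
4 | benzyl bromide | BrCc1ccccc1 | starting material
5 | ethyl 3-(benzyloxy)-4-(tosyloxy)benzoate | CCOC(=O)c1ccc(OS(=O)(=O)c2ccc(C)cc2)c(OCc2ccccc2)c1 | intermediate
6 | ethyl 2-(benzyloxy)acetate | CCOC(=O)COCc1ccccc1 | starting material
7 | lithium enolate of ethyl 2-(benzyloxy)acetate, chelated, O–Li cis to the benzyloxy group (not isolated) | [Li]O/C(OCC)=C\OCc1ccccc1 | intermediate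
8 | ethyl 2-(benzyloxy)-3-[3-(benzyloxy)-4-(tosyloxy)phenyl]-3-oxopropanoate (racemic and labile at C2) | CCOC(=O)C(OCc1ccccc1)C(=O)c1ccc(OS(=O)(=O)c2ccc(C)cc2)c(OCc2ccccc2)c1 | intermediate
9 | phloroglucinol (benzene-1,3,5-triol) | Oc1cc(O)cc(O)c1 | starting material
10 | 2-(benzyloxy)-3-[3-(benzyloxy)-4-(tosyloxy)phenyl]prop-1-ene-1,3-dione (aroylketene; not isolated) | O=C=C(OCc1ccccc1)C(=O)c1ccc(OS(=O)(=O)c2ccc(C)cc2)c(OCc2ccccc2)c1 | intermediate
11 | 2-(benzyloxy)-1-[3-(benzyloxy)-4-(tosyloxy)phenyl]-3-(2,4,6-trihydroxyphenyl)propane-1,3-dione (not isolated) | O=C(c1c(O)cc(O)cc1O)C(OCc1ccccc1)C(=O)c1ccc(OS(=O)(=O)c2ccc(C)cc2)c(OCc2ccccc2)c1 | intermediate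
12 | 3-(benzyloxy)-2-[3-(benzyloxy)-4-(tosyloxy)phenyl]-5,7-dihydroxy-4H-chromen-4-one | O=c1c(OCc2ccccc2)c(-c2ccc(OS(=O)(=O)c3ccc(C)cc3)c(OCc3ccccc3)c2)oc2cc(O)cc(O)c12 | intermediate
13 | 2-[3-hydroxy-4-(tosyloxy)phenyl]-3,5,7-trihydroxy-4H-chromen-4-one (4'-O-tosylquercetin) | O=c1c(O)c(-c2ccc(OS(=O)(=O)c3ccc(C)cc3)c(O)c2)oc2cc(O)cc(O)c12 | intermediate
14 | 4'-O-tosylquercetin 3,7,3'-tris(hydrogen sulfate) | O=c1c(OS(=O)(=O)O)c(-c2ccc(OS(=O)(=O)c3ccc(C)cc3)c(OS(=O)(=O)O)c2)oc2cc(OS(=O)(=O)O)cc(O)c12 | intermediate
15 | quercetin 3,3',7-trissulfate | O=c1c(OS(=O)(=O)O)c(-c2ccc(O)c(OS(=O)(=O)O)c2)oc2cc(OS(=O)(=O)O)cc(O)c12 | target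

**Step count and risks**
Total steps: 7. Longest linear sequence: 7 (1 to 15).

Steps most likely to fail:

1. Step 4 (thermal annulation). The ketene may be diverted into O-acylation and Pechmann-type closure, the O3 benzyl group may be lost in the hot phenolic melt, or the melt may char before C-acylation is complete. The fallback builds the same C4–C4a bond stepwise at low temperature; it sets out from 9 and 5 and comes back at 11. Hoesch acylation of 9 with (benzyloxy)acetonitrile (HCl gas, ZnCl2, Et2O, 0 °C) should give 2-(benzyloxy)-1-(2,4,6-trihydroxyphenyl)ethan-1-iminium chloride F1, which would be hydrolysed in hot water to 2-(benzyloxy)-1-(2,4,6-trihydroxyphenyl)ethan-1-one F2. In parallel, ester 5 would be cleaved with Me3SnOH (1,2-dichloroethane, 80 °C) to 3-(benzyloxy)-4-(tosyloxy)benzoic acid F3 and converted with oxalyl chloride and catalytic DMF into 3-(benzyloxy)-4-(tosyloxy)benzoyl chloride F4. LiN(SiMe3)2 (5 equiv, THF, −78 °C) would turn F2 into the tetralithium enolate-triphenoxide of F2 F5, which would be C-aroylated by F4 (polyanion variant of the Baker–Venkataraman diketone synthesis) to give, after acidification, diketone 11. p-TsOH in toluene at 80 °C would then close 11 to 12.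

2. Step 6 (trisulfation). Sulfation at O3 may stay incomplete while O5 begins to react, leaving a mixture of polar salts that resists separation. The fallback uses neutral, chromatographable sulfate diesters; it sets out from 13 and comes back at 14. Compound 13 would be treated with 2,2,2-trichloroethyl chlorosulfate (3.3 equiv), Et3N and DMAP in THF at 0 °C to give 4'-O-tosylquercetin 3,7,3'-tris(2,2,2-trichloroethyl sulfate) F6, which would be purified on silica gel. Zn dust and HCO2NH4 in MeOH at rt would then fragment the three trichloroethyl groups and deliver 14 as its ammonium salt.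

3. Step 3 (crossed Claisen condensation). The ester enolate may self-condense or attack the sulfonate before the aryl ester is acylated. The fallback replaces acyl substitution by aldol addition and oxidation; it sets out from 5 and comes back at 8. i-Bu2AlH (CH2Cl2, −78 to 0 °C) would reduce 5 to [3-(benzyloxy)-4-(tosyloxy)phenyl]methanol F7, and MnO2 would oxidise this to 3-(benzyloxy)-4-(tosyloxy)benzaldehyde F8. Aldehyde F8 would add enolate 7 at −78 °C to give ethyl 2-(benzyloxy)-3-[3-(benzyloxy)-4-(tosyloxy)phenyl]-3-hydroxypropanoate F9 as a mixture of diastereomers, which is of no consequence, and Dess–Martin periodinane would then give 8.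

**Further compounds**
F1 | step 4 | 2-(benzyloxy)-1-(2,4,6-trihydroxyphenyl)ethan-1-iminium chloride | [NH2+]=C(COCc1ccccc1)c1c(O)cc(O)cc1O.[Cl-]
F2 | step 4 | 2-(benzyloxy)-1-(2,4,6-trihydroxyphenyl)ethan-1-one | O=C(COCc1ccccc1)c1c(O)cc(O)cc1O
F3 | step 4 | 3-(benzyloxy)-4-(tosyloxy)benzoic acid | O=C(O)c1ccc(OS(=O)(=O)c2ccc(C)cc2)c(OCc2ccccc2)c1
F4 | step 4 | 3-(benzyloxy)-4-(tosyloxy)benzoyl chloride | O=C(Cl)c1ccc(OS(=O)(=O)c2ccc(C)cc2)c(OCc2ccccc2)c1
F5 | step 4 | tetralithium enolate-triphenoxide of F2 (enolate geometry not assigned) | [Li]OC(=COCc1ccccc1)c1c(O[Li])cc(O[Li])cc1O[Li]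
F6 | step 6 | 4'-O-tosylquercetin 3,7,3'-tris(2,2,2-trichloroethyl sulfate) | O=c1c(OS(=O)(=O)OCC(Cl)(Cl)Cl)c(-c2ccc(OS(=O)(=O)c3ccc(C)cc3)c(OS(=O)(=O)OCC(Cl)(Cl)Cl)c2)oc2cc(OS(=O)(=O)OCC(Cl)(Cl)Cl)cc(O)c12
F7 | step 3 | [3-(benzyloxy)-4-(tosyloxy)phenyl]methanol | OCc1ccc(OS(=O)(=O)c2ccc(C)cc2)c(OCc2ccccc2)c1
F8 | step 3 | 3-(benzyloxy)-4-(tosyloxy)benzaldehyde | O=Cc1ccc(OS(=O)(=O)c2ccc(C)cc2)c(OCc2ccccc2)c1
F9 | step 3 | ethyl 2-(benzyloxy)-3-[3-(benzyloxy)-4-(tosyloxy)phenyl]-3-hydroxypropanoate (mixture of diastereomers) | CCOC(=O)C(OCc1ccccc1)C(O)c1ccc(OS(=O)(=O)c2ccc(C)cc2)c(OCc2ccccc2)c1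
A1 | direct plan | 2-(allyloxy)-1-[3-(allyloxy)-4-(benzyloxy)phenyl]-3-(2,4,6-trifluorophenyl)propane-1,3-dione | C=CCOC(C(=O)c1ccc(OCc2ccccc2)c(OCC=C)c1)C(=O)c1c(F)cc(F)cc1F
A2 | direct plan | 3-(allyloxy)-2-[3-(allyloxy)-4-(benzyloxy)phenyl]-5,7-difluoro-4H-chromen-4-one | O=c1c(OCC=C)c(-c2ccc(OCc3ccccc3)c(OCC=C)c2)oc2cc(F)cc(F)c12
A3 | direct plan | 3,5,7-tris(allyloxy)-2-[3-(allyloxy)-4-(benzyloxy)phenyl]-4H-chromen-4-one | O=c1c(OCC=C)c(-c2ccc(OCc3ccccc3)c(OCC=C)c2)oc2cc(OCC=C)cc(OCC=C)c12
A4 | direct plan | 2-[4-(benzyloxy)-3-hydroxyphenyl]-3,5,7-trihydroxy-4H-chromen-4-one (4'-O-benzylquercetin) | O=c1c(O)c(-c2ccc(OCc3ccccc3)c(O)c2)oc2cc(O)cc(O)c12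
A5 | direct plan | 4'-O-benzylquercetin 3,7,3'-tris(hydrogen sulfate) | O=c1c(OS(=O)(=O)O)c(-c2ccc(OCc3ccccc3)c(OS(=O)(=O)O)c2)oc2cc(OS(=O)(=O)O)cc(O)c12
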